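The core is cut at C9–C10 and C4–C5. Reading the C8 ketone and C9 carbinol as a glyoxal, C5–C10 as an (E)-trisubstituted alkene and C3/C4 as a (Z)-silyl enol ether opens rings A and B to one achiral chain, (5E,9Z)-9-silyloxy-5-methyl-2-oxoundeca-5,9-dienal. A copper bis(oxazoline) Lewis acid chelates the 1,2-dicarbonyl and starts a Prins–Mukaiyama cascade that closes both rings, forms both bonds and sets C4, C5, C9 and C10 in one operation. The C7 (E)-alkylidene, inversion of C3 during acylation with the separately made trienoic acid, and desilylation complete the synthesis.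

Key step: step 10

Assumption: eremophilane numbering is used for all bicyclic compounds (ring A = C1–C5 and C10, ring B = C5–C10, C11–C13 on C7, C14 on C5, C15 on C4), and the α-ketoaldehyde is taken to bind copper as a glyoxylate does, so that the (S,S)-ligand exposes the Si face of C9.

Step 1
Reactants: 1 2-(2-bromoethyl)-1,3-dioxolane; 2 methacrolein (2-methylprop-2-enal)
Product: 4 1-(1,3-dioxolan-2-yl)-4-methylpent-4-en-3-ol (racemic), via Grignard reagent 3 (not isolated)
Conditions: Mg, THF, 25 °C; then 2, −78 → 0 °C; aq NH4Cl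
Reagents that add atoms: none
Why: Grignard addition: the acetal-protected three-carbon nucleophile adds 1,2 to the enal to give the secondary allylic alcohol needed for the Claisen step, and its racemic carbinol centre is destroyed in step 2.

Step 2
Reactants: 4 1-(1,3-dioxolan-2-yl)-4-methylpent-4-en-3-ol; 5 triethyl orthoacetate
Product: 7 ethyl (E)-7-(1,3-dioxolan-2-yl)-4-methylhept-4-enoate, via ketene acetal 6 (not isolated)
Conditions: 5 (6 equiv), EtCO2H (cat.), 140 °C, EtOH distilled off
Reagents that add atoms: none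
Why: Johnson–Claisen rearrangement: the mixed ketene acetal rearranges through a chair with the acetal-bearing chain equatorial, which should deliver the (E)-trisubstituted alkene (the future C5=C10) together with the two-carbon ester arm (C7, C8).

Step 3
Reactants: 7 ethyl (E)-7-(1,3-dioxolan-2-yl)-4-methylhept-4-enoate
Product: 8 ethyl (E)-4-methyl-8-oxooct-4-enoate
Conditions: 1 M HCl, THF, 23 °C
Reagents that add atoms: water, O
Why: acid-catalysed acetal hydrolysis: the dioxolane is cleaved to the aldehyde while the ethyl ester and the isolated trisubstituted alkene are inert to dilute acid at room temperature.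

Step 4
Reactants: 8 ethyl (E)-4-methyl-8-oxooct-4-enoate; 9 vinylmagnesium bromide
Product: 10 ethyl (E)-8-hydroxy-4-methyldeca-4,9-dienoate (racemic)
Conditions: THF, −78 °C; aq NH4Cl
Reagents that add atoms: none
Why: Grignard 1,2-addition: at −78 °C the aldehyde reacts much faster than the ethyl ester, and the racemic carbinol is oxidised in the next step.

Step 5
Reactants: 10 ethyl (E)-8-hydroxy-4-methyldeca-4,9-dienoate
Product: 11 ethyl (E)-4-methyl-8-oxodeca-4,9-dienoate
Conditions: Dess–Martin periodinane, NaHCO3, CH2Cl2, 0 → 23 °C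
Reagents that add atoms: none
Why: Dess–Martin oxidation: the allylic alcohol is oxidised to the vinyl ketone under buffered, non-nucleophilic conditions that avoid conjugate addition to the sensitive enone.

Step 6
Reactants: 11 ethyl (E)-4-methyl-8-oxodeca-4,9-dienoate
Product: 12 ethyl (4E,8Z)-8-[(tert-butyldimethylsilyl)oxy]-4-methyldeca-4,8-dienoate
Conditions: t-BuMe2SiH, Pt2[(CH2=CHSiMe2)2O]3 (zerovalent platinum, 0.5 mol %), toluene, 0 → 23 °C
Reagents that add atoms: tert-butyldimethylsilane, CC(C)(C)[SiH](C)C
Why: platinum-catalysed 1,4-hydrosilylation of an enone: hydrogen goes to the terminal carbon and silicon to oxygen, so only the C3=C4 enol silane can form (an ethyl ketone would enolise to both sides), and addition through the s-cis enone should place the new methyl cis to oxygen (Z).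

Step 7
Reactants: 12 ethyl (4E,8Z)-8-[(tert-butyldimethylsilyl)oxy]-4-methyldeca-4,8-dienoate
Product: 13 (4E,8Z)-8-[(tert-butyldimethylsilyl)oxy]-4-methyldeca-4,8-dienal
Conditions: i-Bu2AlH (1.05 equiv), CH2Cl2, −78 °C; MeOH, aq potassium sodium tartrate
Reagents that add atoms: none
Why: partial reduction of an ester with a dialkylaluminium hydride: the tetrahedral aluminate is stable at −78 °C and collapses to the aldehyde only on the neutral work-up, which the enol silane tolerates.

Step 8
Reactants: 13 (4E,8Z)-8-[(tert-butyldimethylsilyl)oxy]-4-methyldeca-4,8-dienal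
Product: 14 (5E,9Z)-9-[(tert-butyldimethylsilyl)oxy]-1-hydroxy-5-methylundeca-5,9-dien-2-one
Conditions: (CH2O)n, 3-benzyl-5-(2-hydroxyethyl)-4-methylthiazolium chloride (10 mol %), i-Pr2NEt, THF, 60 °C
Reagents that add atoms: paraformaldehyde (as formaldehyde), C=O
Why: thiazolium carbene-catalysed crossed acyloin condensation (hydroxymethylation): the acyl-anion equivalent formed from the aldehyde adds to formaldehyde, the stronger electrophile, which installs C9 as a primary ketol under mildly basic conditions that the enol silane tolerates.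

Step 9
Reactants: 14 (5E,9Z)-9-[(tert-butyldimethylsilyl)oxy]-1-hydroxy-5-methylundeca-5,9-dien-2-one
Product: 15 (5E,9Z)-9-[(tert-butyldimethylsilyl)oxy]-5-methyl-2-oxoundeca-5,9-dienal
Conditions: Dess–Martin periodinane, pyridine, CH2Cl2, 0 °C; filtered through Celite, used at once
Reagents that add atoms: none
Why: Dess–Martin oxidation: the primary ketol is oxidised to the α-ketoaldehyde under buffered, anhydrous conditions, so that the acid-sensitive enol silane survives and the glyoxal is obtained unhydrated for immediate use.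

Step 10
Reactants: 15 (5E,9Z)-9-[(tert-butyldimethylsilyl)oxy]-5-methyl-2-oxoundeca-5,9-dienal
Product: 17 (4R,5S,9S,10R)-9-hydroxy-4,5-dimethyl-trans-decalin-3,8-dione, via silyl ether 16 (not isolated)
Conditions: Cu(OTf)2 (20 mol %), 2,2'-isopropylidenebis[(4S)-4-tert-butyl-2-oxazoline] (22 mol %), 2,6-di-tert-butyl-4-methylpyridine (20 mol %), 4 Å MS, CH2Cl2, −78 → −40 °C, 15 added slowly to 2 mM; then aq HF, MeCN, 0 °C
Reagents that add atoms: none
Why: Proposed new method: two-point binding of the C8/C9 1,2-dicarbonyl to the square-planar divalent copper complex should activate only the aldehyde and shield one of its faces, so that C10 of the alkene attacks the Si face of C9 (6-endo Prins-type closure of ring B) and the developing tertiary C5 cation is captured by C4 of the enol silane (6-endo closure of ring A), after which the silyl group moves to O9 and releases the catalyst; the closest known reactions are Lewis-acid Prins-initiated cation–olefin bicyclisations terminated by enol silanes and copper bis(oxazoline) carbonyl-ene and Mukaiyama aldol reactions of chelating glyoxylates and pyruvates. C9 is set in the absolute sense by the ligand and in the relative sense by the s-cis chelate, which keeps O9 eclipsed with C8=O and therefore equatorial. C10 and C5 follow from anti addition across the (E)-alkene in a chair–chair array, which gives the trans ring fusion with C14 axial. C4 follows from the (Z)-enol silane, whose methyl is cis to oxygen and so ends equatorial and cis to C14; any axial epimer could be equilibrated next to the C3 ketone. The step needs cation capture to outrun ene-type proton loss from C14 or C6 and intermolecular aldol addition, which the pre-organised chair, the nucleophilic enol silane, high dilution and the hindered pyridine buffer should secure; the fluoride work-up converges free and O9-silylated product onto the ketol, which can be recrystallised to raise its enantiomeric purity.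

Step 11
Reactants: 17 (4R,5S,9S,10R)-9-hydroxy-4,5-dimethyl-trans-decalin-3,8-dione
Product: 16 (4R,5S,9S,10R)-9-[(tert-butyldimethylsilyl)oxy]-4,5-dimethyl-trans-decalin-3,8-dione
Conditions: TBSOTf, 2,6-lutidine, CH2Cl2, −78 → 0 °C
Reagents that add atoms: tert-butyldimethylsilyl trifluoromethanesulfonate, CC(C)(C)[Si](C)(C)OS(=O)(=O)C(F)(F)F
Why: silylation with a silyl triflate: the equatorial secondary carbinol is capped at low temperature without enolising either ketone, and the bulky ether protects O9 and deactivates C8 for step 12.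

Step 12
Reactants: 16 (4R,5S,9S,10R)-9-[(tert-butyldimethylsilyl)oxy]-4,5-dimethyl-trans-decalin-3,8-dione
Product: 18 (4R,5S,9S,10R)-9-[(tert-butyldimethylsilyl)oxy]-3,3-(ethylenedioxy)-4,5-dimethyl-trans-decalin-8-one
Conditions: (Me3SiOCH2)2, Me3SiOTf (5 mol %), CH2Cl2, −78 → −30 °C; pyridine
Reagents that add atoms: 1,2-bis(trimethylsilyloxy)ethane, C[Si](C)(C)OCCO[Si](C)(C)C
Why: silyl-triflate catalysed ketalisation with a bis-silyl glycol: the C3 ketone should react under kinetic control, whereas C8 is flanked by the silyloxy group, which shields it and destabilises the oxocarbenium intermediate.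

Step 13
Reactants: 18 (4R,5S,9S,10R)-9-[(tert-butyldimethylsilyl)oxy]-3,3-(ethylenedioxy)-4,5-dimethyl-trans-decalin-8-one; 19 1-[(tert-butyldimethylsilyl)oxy]propan-2-one
Product: 22 (4R,5S,9S,10R,7(11)E)-9,12-bis[(tert-butyldimethylsilyl)oxy]-3,3-(ethylenedioxy)eremophil-7(11)-en-8-one, via lithium aldolate 20 (not isolated), via tertiary acetate 21 (not isolated)
Conditions: LDA, THF, −78 °C; 19, −78 °C; Ac2O, −78 → 0 °C; DBU, 23 °C
Reagents that add atoms: none
Why: aldol addition followed by E1cB elimination (aldol condensation): LDA removes a C7 proton (C9 is a hindered silyloxy methine), the aldolate is trapped as its acetate before it can revert, and DBU eliminates through the C7 enolate, in which the bulky, electron-rich CH2OSi arm should avoid the enolate oxygen so that the methyl is expected to end cis to C8=O, i.e. (E), any (Z)-isomer being removed by chromatography.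

Step 14
Reactants: 22 (4R,5S,9S,10R,7(11)E)-9,12-bis[(tert-butyldimethylsilyl)oxy]-3,3-(ethylenedioxy)eremophil-7(11)-en-8-one
Product: 23 (4R,5S,9S,10R,7(11)E)-9,12-bis[(tert-butyldimethylsilyl)oxy]eremophil-7(11)-ene-3,8-dione
Conditions: In(OTf)3 (2 mol %), acetone/H2O (20:1), 23 °C
Reagents that add atoms: water, O
Why: Lewis-acid catalysed ketal hydrolysis: the strained C3 dioxolane (one oxygen is syn-axial to C14) should be cleaved under near-neutral conditions that leave both silyl ethers and the enone geometry intact.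

Step 15
Reactants: 23 (4R,5S,9S,10R,7(11)E)-9,12-bis[(tert-butyldimethylsilyl)oxy]eremophil-7(11)-ene-3,8-dione
Product: 24 (3S,4R,5R,9S,10R,7(11)E)-9,12-bis[(tert-butyldimethylsilyl)oxy]-3-hydroxyeremophil-7(11)-en-8-one (3-OH axial)
Conditions: LiBH(s-Bu)3 (1.1 equiv), THF, −78 °C; aq NH4Cl
Reagents that add atoms: none
Why: bulky trialkylborohydride reduction: the saturated C3 ketone should react in preference to the hindered tetrasubstituted C8 enone, and hydride arrives along the equatorial direction because the axial face is blocked by the syn-axial C14 methyl, which gives the axial (3S)-alcohol needed for the inversion in step 19.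

Step 16
Reactants: 25 (E)-oct-2-enal
Product: 26 (E)-non-3-en-1-yne
Conditions: Me3SiCHN2, n-BuLi, THF, −78 °C; 25, −78 → 0 °C
Reagents that add atoms: (trimethylsilyl)diazomethane, C[Si](C)(C)C=[N+]=[N-]
Why: Colvin rearrangement: 1,2-addition of lithiated silyldiazomethane to the enal, loss of silanolate and nitrogen and a 1,2-hydride shift of the alkylidene carbene give the terminal enyne with the (E)-alkene untouched.

Step 17
Reactants: 26 (E)-non-3-en-1-yne
Product: 28 (1E,3E)-1-iodo-2-methylnona-1,3-diene, via alkenylalane 27 (not isolated)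
Conditions: Me3Al, Cp2ZrCl2 (20 mol %), CH2Cl2, 0 → 23 °C; then I2, THF, −30 °C
Reagents that add atoms: trimethylaluminium, C[Al](C)C; iodine, II
Why: zirconium-catalysed carboalumination and iodinolysis: methyl and aluminium add syn across the alkyne with aluminium at the terminus, and iodine replaces aluminium with retention, which fixes the (E)-trisubstituted alkene of the acid.

Step 18
Reactants: 28 (1E,3E)-1-iodo-2-methylnona-1,3-diene; 29 acrylic acid
Product: 30 (2E,4E,6E)-5-methyldodeca-2,4,6-trienoic acid
Conditions: Pd(OAc)2 (5 mol %), K2CO3, Bu4NCl, DMF, 40 °C; aq citric acid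
Reagents that add atoms: none
Why: Heck reaction: oxidative addition of the alkenyl iodide occurs with retention, and syn insertion of acrylate followed by syn β-hydride elimination gives the new (E)-alkene, so the all-(E) trienoic acid should result directly.

Step 19
Reactants: 24 (3S,4R,5R,9S,10R,7(11)E)-9,12-bis[(tert-butyldimethylsilyl)oxy]-3-hydroxyeremophil-7(11)-en-8-one; 30 (2E,4E,6E)-5-methyldodeca-2,4,6-trienoic acid
Product: 31 (3R,4R,5R,9S,10R,7(11)E)-9,12-bis[(tert-butyldimethylsilyl)oxy]-8-oxoeremophil-7(11)-en-3-yl (2E,4E,6E)-5-methyldodeca-2,4,6-trienoate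
Conditions: PPh3, DIAD, toluene, 0 → 23 °C
Reagents that add atoms: none
Why: Mitsunobu esterification: the carboxylate displaces the axial oxyphosphonium group from the open lower face with inversion, so acylation and correction of C3 to the equatorial (3R) ester occur together while O9 and O12 stay silylated.

Step 20
Reactants: 31 (3R,4R,5R,9S,10R,7(11)E)-9,12-bis[(tert-butyldimethylsilyl)oxy]-8-oxoeremophil-7(11)-en-3-yl (2E,4E,6E)-5-methyldodeca-2,4,6-trienoate
Product: 32 (3R,4R,5R,9S,10R,7(11)E)-9,12-dihydroxy-8-oxoeremophil-7(11)-en-3-yl (2E,4E,6E)-5-methyldodeca-2,4,6-trienoate (CNP0226738.2)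
Conditions: HF·pyridine, pyridine, THF, 0 → 23 °C
Reagents that add atoms: none
Why: fluoride-mediated desilylation: buffered HF·pyridine should cleave both silyl ethers without touching the trienoate, the α-ketol or the (E)-hydroxy enone, whose C12 hydroxyl cannot reach C8.

Compound list
1 | 2-(2-bromoethyl)-1,3-dioxolane | BrCCC1OCCO1 | starting material
2 | methacrolein (2-methylprop-2-enal) | CC(=C)C=O | starting material
3 | [2-(1,3-dioxolan-2-yl)ethyl]magnesium bromide | Br[Mg]CCC1OCCO1 | intermediate
4 | 1-(1,3-dioxolan-2-yl)-4-methylpent-4-en-3-ol (racemic) | CC(=C)C(O)CCC1OCCO1 | intermediate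
5 | triethyl orthoacetate | CCOC(C)(OCC)OCC | starting material
6 | 2-{3-[(1-ethoxyethenyl)oxy]-4-methylpent-4-en-1-yl}-1,3-dioxolane (mixed ketene acetal) | C=C(OCC)OC(CCC1OCCO1)C(C)=C | intermediate
7 | ethyl (E)-7-(1,3-dioxolan-2-yl)-4-methylhept-4-enoate | CCOC(=O)CC/C(C)=C/CCC1OCCO1 | intermediate
8 | ethyl (E)-4-methyl-8-oxooct-4-enoate | CCOC(=O)CC/C(C)=C/CCC=O | intermediate
9 | vinylmagnesium bromide | C=C[Mg]Br | starting material
10 | ethyl (E)-8-hydroxy-4-methyldeca-4,9-dienoate (racemic) | CCOC(=O)CC/C(C)=C/CCC(O)C=C | intermediate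
11 | ethyl (E)-4-methyl-8-oxodeca-4,9-dienoate | CCOC(=O)CC/C(C)=C/CCC(=O)C=C | intermediate
12 | ethyl (4E,8Z)-8-[(tert-butyldimethylsilyl)oxy]-4-methyldeca-4,8-dienoate | CCOC(=O)CC/C(C)=C/CC/C(O[Si](C)(C)C(C)(C)C)=C/C | intermediate
13 | (4E,8Z)-8-[(tert-butyldimethylsilyl)oxy]-4-methyldeca-4,8-dienal | O=CCC/C(C)=C/CC/C(O[Si](C)(C)C(C)(C)C)=C/C | intermediate
14 | (5E,9Z)-9-[(tert-butyldimethylsilyl)oxy]-1-hydroxy-5-methylundeca-5,9-dien-2-one | OCC(=O)CC/C(C)=C/CC/C(O[Si](C)(C)C(C)(C)C)=C/C | intermediate
15 | (5E,9Z)-9-[(tert-butyldimethylsilyl)oxy]-5-methyl-2-oxoundeca-5,9-dienal (key-step precursor) | O=CC(=O)CC/C(C)=C/CC/C(O[Si](C)(C)C(C)(C)C)=C/C | intermediate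
16 | (4R,5S,9S,10R)-9-[(tert-butyldimethylsilyl)oxy]-4,5-dimethyl-trans-decalin-3,8-dione | O=C1CC[C@H]2[C@H](O[Si](C)(C)C(C)(C)C)C(=O)CC[C@]2(C)[C@H]1C | intermediate
17 | (4R,5S,9S,10R)-9-hydroxy-4,5-dimethyl-trans-decalin-3,8-dione (4-Me equatorial, 5-Me axial, 9-OH equatorial; key-step product) | O=C1CC[C@H]2[C@H](O)C(=O)CC[C@]2(C)[C@H]1C | intermediate
18 | (4R,5S,9S,10R)-9-[(tert-butyldimethylsilyl)oxy]-3,3-(ethylenedioxy)-4,5-dimethyl-trans-decalin-8-one | O1CCOC12CC[C@H]3[C@H](O[Si](C)(C)C(C)(C)C)C(=O)CC[C@]3(C)[C@H]2C | intermediate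
19 | 1-[(tert-butyldimethylsilyl)oxy]propan-2-one | CC(=O)CO[Si](C)(C)C(C)(C)C | starting material
20 | lithium aldolate: 18 bearing at C7 a 1-[(tert-butyldimethylsilyl)oxy]-2-(lithiooxy)propan-2-yl group (C7/C11 epimers) | O1CCOC12CC[C@H]3[C@H](O[Si](C)(C)C(C)(C)C)C(=O)C(C(C)(O[Li])CO[Si](C)(C)C(C)(C)C)C[C@]3(C)[C@H]2C | intermediate
21 | tertiary acetate: 18 bearing at C7 a 2-acetoxy-1-[(tert-butyldimethylsilyl)oxy]propan-2-yl group (C7/C11 epimers) | O1CCOC12CC[C@H]3[C@H](O[Si](C)(C)C(C)(C)C)C(=O)C(C(C)(OC(C)=O)CO[Si](C)(C)C(C)(C)C)C[C@]3(C)[C@H]2C | intermediate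
22 | (4R,5S,9S,10R,7(11)E)-9,12-bis[(tert-butyldimethylsilyl)oxy]-3,3-(ethylenedioxy)eremophil-7(11)-en-8-one (C13 cis to C8=O) | O1CCOC12CC[C@H]3[C@H](O[Si](C)(C)C(C)(C)C)C(=O)/C(=C(\C)CO[Si](C)(C)C(C)(C)C)C[C@]3(C)[C@H]2C | intermediate
23 | (4R,5S,9S,10R,7(11)E)-9,12-bis[(tert-butyldimethylsilyl)oxy]eremophil-7(11)-ene-3,8-dione | O=C1CC[C@H]2[C@H](O[Si](C)(C)C(C)(C)C)C(=O)/C(=C(\C)CO[Si](C)(C)C(C)(C)C)C[C@]2(C)[C@H]1C | intermediate
24 | (3S,4R,5R,9S,10R,7(11)E)-9,12-bis[(tert-butyldimethylsilyl)oxy]-3-hydroxyeremophil-7(11)-en-8-one (3-OH axial) | O[C@H]1CC[C@H]2[C@H](O[Si](C)(C)C(C)(C)C)C(=O)/C(=C(\C)CO[Si](C)(C)C(C)(C)C)C[C@]2(C)[C@H]1C | intermediate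
25 | (E)-oct-2-enal | CCCCC/C=C/C=O | starting material
26 | (E)-non-3-en-1-yne | CCCCC/C=C/C#C | intermediate
27 | dimethyl[(1E,3E)-2-methylnona-1,3-dien-1-yl]alane | CCCCC/C=C/C(C)=C/[Al](C)C | intermediate
28 | (1E,3E)-1-iodo-2-methylnona-1,3-diene | CCCCC/C=C/C(C)=C/I | intermediate
29 | acrylic acid | C=CC(=O)O | starting material
30 | (2E,4E,6E)-5-methyldodeca-2,4,6-trienoic acid | CCCCC/C=C/C(C)=C/C=C/C(=O)O | intermediate
31 | (3R,4R,5R,9S,10R,7(11)E)-9,12-bis[(tert-butyldimethylsilyl)oxy]-8-oxoeremophil-7(11)-en-3-yl (2E,4E,6E)-5-methyldodeca-2,4,6-trienoate | CCCCC/C=C/C(C)=C/C=C/C(=O)O[C@@H]1CC[C@H]2[C@H](O[Si](C)(C)C(C)(C)C)C(=O)/C(=C(\C)CO[Si](C)(C)C(C)(C)C)C[C@]2(C)[C@H]1C | intermediate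
32 | (3R,4R,5R,9S,10R,7(11)E)-9,12-dihydroxy-8-oxoeremophil-7(11)-en-3-yl (2E,4E,6E)-5-methyldodeca-2,4,6-trienoate (CNP0226738.2) | CCCCC/C=C/C(C)=C/C=C/C(=O)O[C@@H]1CC[C@H]2[C@H](O)C(=O)/C(=C(\C)CO)C[C@]2(C)[C@H]1C | target

Total step count: 20. Longest linear sequence: 17 steps (steps 1–15, 19 and 20); the acid 30 is made in three steps (16–18).

Steps most likely to fail

1. Step 10. The C5 cation may lose a proton from C14 or C6 before ring A closes (ene-type termination). The enol silane may add to a copper-bound glyoxal of a second molecule. Face selection at C9 may be poor, or silyl transfer to O9 may be too slow for the catalyst to turn over. The fallback uses known chemistry and gives up catalytic enantiocontrol. It sets out from 15: a stoichiometric, proton-scavenging aluminium Lewis acid (MeAlCl2, CH2Cl2, −78 °C) promotes the Prins-initiated cation–olefin bicyclisation with enol silane termination under substrate control. After the same aqueous HF work-up this should give the racemic ketol, that is 17 together with its enantiomer, (4S,5R,9R,10S)-9-hydroxy-4,5-dimethyl-trans-decalin-3,8-dione F1. Preparative chromatography on a chiral stationary phase separates the two, and the route is rejoined at 17.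

2. Step 13. The tertiary aldolate may revert before it is acetylated, and the E1cB elimination may be unselective, giving the (Z)-alkylidene or deconjugated isomers, because methyl and CH2OSi differ little in size. The fallback sets out from 18 and 19 and replaces the elimination under enolate control by a stereospecific syn elimination. The aldol addition is run alone (LDA, THF, −78 °C, AcOH quench at −78 °C) and the C11 epimers are separated. The (7S,11R)-aldol, (4R,5S,7S,9S,10R,11R)-9,12-bis[(tert-butyldimethylsilyl)oxy]-3,3-(ethylenedioxy)-11-hydroxyeremophilan-8-one F2, is dehydrated with the Burgess reagent (benzene, 50 °C). In this syn elimination H7 and O11 eclipse with C13 over C8, so only the (E)-enone can form, and the route is rejoined at 22. The (7S,11S)-aldol, the C11 epimer of F2, F3, is returned to 18 by base-induced retro-aldol cleavage and recycled.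

3. Step 19. The axial oxyphosphonium ion has anti-periplanar hydrogens at C2 and C4 and may eliminate instead of being displaced, or the hindered carbinol (syn-axial to C14) may not be activated by the weakly acidic trienoic acid. The fallback sets out from 24 and replaces inversion by thermodynamic equilibration. Under Meerwein–Ponndorf–Verley/Oppenauer conditions (Al(Oi-Pr)3, i-PrOH, trace acetone, toluene, 80 °C) the carbinol should epimerise through the ketone to the equatorial alcohol, (3R,4R,5R,9S,10R,7(11)E)-9,12-bis[(tert-butyldimethylsilyl)oxy]-3-hydroxyeremophil-7(11)-en-8-one F4, while the hindered enone is expected to stay untouched. Carbodiimide acylation of F4 with 30 (EDC·HCl, DMAP, CH2Cl2) proceeds with retention and rejoins the route at 31.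

Further compounds
F1 | step 10 | (4S,5R,9R,10S)-9-hydroxy-4,5-dimethyl-trans-decalin-3,8-dione (enantiomer of 17) | O=C1CC[C@@H]2[C@@H](O)C(=O)CC[C@@]2(C)[C@@H]1C
F2 | step 13 | (4R,5S,7S,9S,10R,11R)-9,12-bis[(tert-butyldimethylsilyl)oxy]-3,3-(ethylenedioxy)-11-hydroxyeremophilan-8-one | O1CCOC12CC[C@H]3[C@H](O[Si](C)(C)C(C)(C)C)C(=O)[C@H]([C@@](C)(O)CO[Si](C)(C)C(C)(C)C)C[C@]3(C)[C@H]2C
F3 | step 13 | (4R,5S,7S,9S,10R,11S)-9,12-bis[(tert-butyldimethylsilyl)oxy]-3,3-(ethylenedioxy)-11-hydroxyeremophilan-8-one | O1CCOC12CC[C@H]3[C@H](O[Si](C)(C)C(C)(C)C)C(=O)[C@H]([C@](C)(O)CO[Si](C)(C)C(C)(C)C)C[C@]3(C)[C@H]2C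
F4 | step 19 | (3R,4R,5R,9S,10R,7(11)E)-9,12-bis[(tert-butyldimethylsilyl)oxy]-3-hydroxyeremophil-7(11)-en-8-one (3-OH equatorial) | O[C@@H]1CC[C@H]2[C@H](O[Si](C)(C)C(C)(C)C)C(=O)/C(=C(\C)CO[Si](C)(C)C(C)(C)C)C[C@]2(C)[C@H]1C
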